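**Retrosynthetic overview**
1. Feature (longipinane numbering: C1 ketone, C3 CH–Me, C6 CMe2, C7/C8 ester carbinols, C10 quaternary C–Me): the cyclobutane C4–C5–C11–C10 is spanned from C4 to C11 by C3–C2–C1, a bicyclo[3.1.1]heptane in which C5 can stand at the ketene-carbonyl level and C10 carries the methyl/chain pair of an E-trisubstituted alkene.
2. Last ring: the C6–C5 bond of the cycloheptane, from a C6 radical (7,6-epoxide) onto the C5 cyclobutanone; then C5–OH removal, ozonolysis of C1=CH2, bis-angeloylation of the 7,8-diol.
3. Strategic disconnection: C5–C4 and C11–C10 by intramolecular [2+2] cycloaddition of a vinylketene from an acyclic 3-methyl-2-enoyl chloride; the exocyclic methylene masks the C1 ketone.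
4. Chain: olefination of a methyl ketone; Rh-catalysed asymmetric 1,4-addition of an E-alkenylboronate to pent-3-en-2-one (sets C3); carboalumination of an (S)-homopropargylic alcohol from 3-methylbut-2-enal (sets C8).
5. Ring order: cyclobutane and six-membered ring together (step 9), cycloheptane afterwards (step 13).

Key step: step 9

Remark 1: the catalyst antipodes in steps 1 and 5 are named from the accepted transition-state models; each is checked on the first run and the mirror-image catalyst used if the sense is reversed.
Remark 2: a free C8 hydroxyl can close reversibly onto the strained C5 ketone as a bridged lactol; such compounds are listed as the open hydroxy ketones, and C8–OH is capped as a TES ether before the radical step so that the carbonyl is free.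

Step 1
Reactants: 1 3-methylbut-2-enal; 2 allenylboronic acid pinacol ester
Product: 3 (S)-6-methylhept-5-en-1-yn-4-ol
Conditions: (S)-TRIP phosphoric acid [(S)-3,3'-bis(2,4,6-triisopropylphenyl)-1,1'-binaphthyl-2,2'-diyl hydrogen phosphate] (10 mol %), 4 Å MS, toluene, −20 °C
Reagents that add atoms: none
Why: Chiral phosphoric acid-catalysed propargylboration, in which the allenylboronate adds through a closed six-membered SE2' transition state held by hydrogen bonds from the catalyst to a boronate oxygen and the formyl hydrogen, so the propargyl group should reach the Si face of the aldehyde and set C8 as S.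

Step 2
Reactants: 3 (S)-6-methylhept-5-en-1-yn-4-ol
Product: 5 (S,E)-1-iodo-2,6-dimethylhepta-1,5-dien-4-ol, via alkenyldimethylalane 4 (not isolated)
Conditions: AlMe3 (3 equiv), Cp2ZrCl2 (0.25 equiv), CH2Cl2, 0 °C → rt; then I2, THF, −30 → 0 °C; aq. K2CO3
Reagents that add atoms: trimethylaluminium C[Al](C)C; iodine II
Why: Negishi zirconium-catalysed carboalumination adds methyl and aluminium syn across the terminal alkyne with methyl on the internal carbon (the hydroxyl rides as its aluminium alkoxide), and iodinolysis with retention should give the E iodide with iodine trans to the C9 chain.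

Step 3
Reactants: 5 (S,E)-1-iodo-2,6-dimethylhepta-1,5-dien-4-ol
Product: 6 TBS ether of 5
Conditions: TBSCl, imidazole, DMF, rt
Reagents that add atoms: tert-butyldimethylsilyl chloride CC(C)(C)[Si](C)(C)Cl
Why: Routine silylation of a secondary alcohol; the TBS ether protects C8–O through the basic and organometallic steps up to the cycloaddition.

Step 4
Reactants: 6 TBS ether of 5
Product: 7 (1E,4S)-alkenyl pinacolboronate
Conditions: B2pin2, PdCl2(PPh3)2 (3 mol %), PPh3 (6 mol %), KOPh, toluene, 50 °C
Reagents that add atoms: bis(pinacolato)diboron CC1(C)OB(OC1(C)C)B1OC(C)(C)C(C)(C)O1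
Why: Miyaura borylation of an alkenyl iodide (oxidative addition, boryl transfer from the phenoxide-activated diboron, reductive elimination) should proceed with retention of the E geometry.

Step 5
Reactants: 7 (1E,4S)-alkenyl pinacolboronate; 8 (E)-pent-3-en-2-one
Product: 9 (4R,5E,8S)-8-(tert-butyldimethylsilyloxy)-4,6,10-trimethylundeca-5,9-dien-2-one
Conditions: [Rh(OH)((S)-BINAP)]2 (3 mol %), KOH (20 mol %), 8 (3 equiv), dioxane/H2O 10:1, 50 °C
Reagents that add atoms: none
Why: Hayashi–Miyaura rhodium-catalysed asymmetric 1,4-addition, in which the alkenyl group passes from boron to rhodium, the enone inserts with its face fixed by the BINAP quadrants (Re face of the β-carbon) and the oxa-π-allyl rhodium is hydrolysed, so C3 should be set as R under catalyst control, the remote C8 centre being a spectator and the alkene geometry retained.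

Step 6
Reactants: 9 (4R,5E,8S)-methyl ketone; 10 triethyl phosphonoacetate
Product: 11 ethyl (2E,5R,6E,9S)-9-(tert-butyldimethylsilyloxy)-3,5,7,11-tetramethyldodeca-2,6,10-trienoate
Conditions: NaH, 10, THF, 0 °C; then 9, 0 → 60 °C
Reagents that add atoms: none
Why: Horner–Wadsworth–Emmons olefination of the methyl ketone should give the trisubstituted enoate mainly as the 2E isomer (minor 2Z isomer removed by chromatography), and C3, being β to the ketone, cannot epimerise.

Step 7
Reactants: 11 ethyl trienoate
Product: 12 (2E,5R,6E,9S)-9-(tert-butyldimethylsilyloxy)-3,5,7,11-tetramethyldodeca-2,6,10-trienoic acid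
Conditions: LiOH, THF/MeOH/H2O, 50 °C; then cold 0.5 M HCl to pH 4
Reagents that add atoms: lithium hydroxide [Li+].[OH-]
Why: Saponification of the conjugated ester leaves the secondary TBS ether and both stereocentres untouched, and acidification only to pH 4 avoids desilylation.

Step 8
Reactants: 12 trienoic acid
Product: 13 (2E,5R,6E,9S)-trienoyl chloride
Conditions: 1-chloro-N,N,2-trimethylprop-1-en-1-amine (1.3 equiv), CH2Cl2, 0 °C → rt; evaporate, use crude
Reagents that add atoms: 1-chloro-N,N,2-trimethylprop-1-en-1-amine CC(C)=C(Cl)N(C)C
Why: The α-chloroenamine converts the acid into its chloride under neutral conditions with only a neutral amide as by-product, so the acid-labile allylic silyl ether and the alkenes survive.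

Step 9
Reactants: 13 trienoyl chloride
Product: 15 2-methylidenebicyclo[3.1.1]heptan-6-one cycloadduct, via vinylketene 14 (not isolated)
Conditions: Et3N (5 equiv), toluene, reflux; 13 added over 8 h by syringe pump (final 0.005 M), then 2 h
Reagents that add atoms: none
Why: Triethylamine removes a γ-proton from the methyl group on C1 with loss of chloride to give vinylketene 14, whose electrophilic central carbon C5 is attacked by the electron-rich C4=C10 alkene in a thermal [2+2] cycloaddition that is concerted but uneven in timing (C5–C4 bond ahead, positive charge building on the tertiary C10, which then closes onto C11); the closest known reaction type is the intramolecular [2+2] cycloaddition of vinylketenes from geranoyl- and farnesoyl-type 3-methylalk-2-enoyl chlorides, which gives 2-methylidenebicyclo[3.1.1]heptan-6-ones. Two rings close in this one event: the six-membered ring C1–C2–C3–C4–C5–C11 through the leading C5–C4 bond (exo with respect to the alkene, C10 left outside), and the cyclobutane C4–C5–C11–C10 through the C11–C10 bond, the crossed mode that the three-atom tether and the alkene polarity impose, so a bridged bicyclo[3.1.1] and not a fused bicyclo[3.2.0] skeleton should result. C10 is set by the E alkene geometry, which is transferred suprafacially and places the C10 methyl syn and the C9 chain anti to the C1–C3 bridge, while C4 and C11 follow from the cage once the alkene face is chosen. That face is chosen by C3: 1,3-allylic strain against the C10 methyl keeps the C3–H bond in the alkene plane, so the tether and ketene can reach only the face that leaves the C3 methyl on the side of the C5 carbonyl bridge, as in the target; this control is argued from conformational analysis and has no direct precedent for an allylic stereocentre on the tether. The step further needs deprotonation at the methyl group and not at C2 (favoured by the branching at C3 and by the methyl being cis to the acyl group in the 2E isomer) and unimolecular capture of the ketene (secured by slow addition into hot dilute toluene); the distal C6=C7 alkene is out of reach and the product ketone cannot enolise.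

Step 10
Reactants: 15 cycloadduct (C8–OTBS)
Product: 16 cycloadduct with free C8–OH
Conditions: HF·pyridine, pyridine, THF, 0 °C → rt
Reagents that add atoms: none
Why: Fluoride cleavage of the TBS ether under buffered, non-basic conditions, chosen so that no alkoxide is generated next to the strained, non-enolisable cyclobutanone, which a basic fluoride source could open.

Step 11
Reactants: 16 cycloadduct with free C8–OH
Product: 17 threo 7,6-epoxy-8-ol
Conditions: Ti(OiPr)4 (20 mol %), t-BuOOH (2 equiv, in decane), 4 Å MS, CH2Cl2, −20 °C
Reagents that add atoms: tert-butyl hydroperoxide CC(C)(C)OO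
Why: Hydroxyl-directed epoxidation (tartrate-free Sharpless titanium alkoxide/hydroperoxide system), in which the metal bound to C8–O delivers oxygen only to the C6=C7 alkene and 1,3-allylic strain between the C8 substituent and the cis methyl on C6 holds C8–H in the alkene plane, so the threo epoxy alcohol should form and fix C7 relative to C8, with the exocyclic methylene and the ketone untouched.

Step 12
Reactants: 17 threo epoxy alcohol
Product: 18 8-O-TES epoxy ketone
Conditions: TESCl, imidazole, DMAP (cat.), DMF, 0 °C → rt
Reagents that add atoms: triethylsilyl chloride CC[Si](CC)(CC)Cl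
Why: Silylation of the secondary C8 hydroxyl draws any bridged lactol back to the open form and keeps the C5 carbonyl free for the radical step, the epoxide being stable to these conditions.

Step 13
Reactants: 18 8-O-TES epoxy ketone
Product: 19 1-methylidenelongipinane-5,7,8-triol 8-TES ether
Conditions: Cp2TiCl2 (3 equiv), Mn dust (8 equiv), THF, rt (green Cp2TiCl, about 0.02 M); 18 in THF added over 4 h; aq. NaH2PO4
Reagents that add atoms: none
Why: Proposed new method: Cp2TiCl opens the epoxide by inner-sphere electron transfer to the more substituted radical (tertiary C6), leaving the C7–O bond and its configuration intact; the C6 radical, held under C5 by the cage, should add 7-exo to the strained cyclobutanone carbonyl, and the resulting cyclobutoxyl radical must be reduced by a second trivalent titanium (most plausibly already bound to the carbonyl oxygen) before it can cleave the C5–C11 bond to an allyl radical, which is why titanium is kept dilute but always in excess over slowly added substrate; the closest known reaction type is the Cp2TiCl-mediated cyclisation of epoxide-derived radicals onto aldehyde and ketone carbonyls to three- to six-membered cycloalkanols (Nugent–RajanBabu epoxide opening), not yet shown for a seven-membered ring or a cyclobutanone acceptor; C5 can only form with C6 anti to the C1–C3 bridge because the chain reaches the carbonyl from that face alone.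

Step 14
Reactants: 19 5,7-diol 8-TES ether
Product: 20 1-methylidenelongipinane-5,7,8-triol 7,8-bis-TES ether
Conditions: TESOTf (1.2 equiv), 2,6-lutidine, CH2Cl2, −78 °C
Reagents that add atoms: triethylsilyl triflate CC[Si](CC)(CC)OS(=O)(=O)C(F)(F)F
Why: Silyl triflate silylation of the hindered secondary C7 hydroxyl, with which the tertiary C5 cyclobutanol (flanked by the quaternary C6 and two ring-fusion carbons) should not compete at −78 °C.

Step 15
Reactants: 20 7,8-bis-TES ether with free C5–OH
Product: 21 C5 methyl oxalate of 20
Conditions: ClC(O)CO2Me (3 equiv), Et3N, DMAP, CH2Cl2, 0 °C → rt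
Reagents that add atoms: methyl chlorooxalate COC(=O)C(=O)Cl
Why: DMAP-catalysed acylation with the small, highly electrophilic methyl chlorooxalate should esterify even this tertiary alcohol, and the oxalate cannot eliminate because every β-position is a ring-fusion or quaternary carbon.

Step 16
Reactants: 21 C5 methyl oxalate
Product: 22 7,8-bis(triethylsilyloxy)-1-methylidenelongipinane
Conditions: Bu3SnH (2 equiv), AIBN (0.2 equiv), toluene, 110 °C
Reagents that add atoms: none
Why: Barton–McCombie-type radical deoxygenation through the methyl oxalate of a tertiary alcohol, in which the stannyl radical adds to the oxalate, the C5–O bond cleaves to the tertiary cyclobutyl radical (slow to ring-open), and hydrogen transfer from the stannane can occur only at the site the oxygen left because C6 is tied to C10 on the other face, so C5–H ends syn to the C1–C3 bridge.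

Step 17
Reactants: 22 7,8-bis(triethylsilyloxy)-1-methylidenelongipinane
Product: 24 7,8-bis(triethylsilyloxy)longipinan-1-one, via ozonide 23 (not isolated)
Conditions: O3, CH2Cl2, −78 °C; then PPh3, −78 °C → rt
Reagents that add atoms: ozone [O-][O+]=O
Why: Ozonolysis (Criegee mechanism) of the only alkene, followed by reductive cleavage of the ozonide, unmasks the C1 ketone, and the adjacent ring-fusion centre C11 cannot epimerise within the cage.

Step 18
Reactants: 24 7,8-bis(triethylsilyloxy)longipinan-1-one
Product: 25 7,8-dihydroxylongipinan-1-one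
Conditions: HF·pyridine, pyridine, THF, 0 °C → rt
Reagents that add atoms: none
Why: Buffered fluoride cleavage of both TES ethers should free the trans-7,8-diol without touching the ketone.

Step 19
Reactants: 25 7,8-dihydroxylongipinan-1-one; 26 angelic acid
Product: 28 7,8-bis(angeloyloxy)longipinan-1-one (target CNP0109825.1), via mixed anhydride 27 (not isolated)
Conditions: 26 (6 equiv), 2,4,6-trichlorobenzoyl chloride (6 equiv), Et3N (6 equiv), toluene, rt, 2 h; then 25, toluene, 80 °C
Reagents that add atoms: none
Why: Yamaguchi-type acylation, in which both secondary hydroxyls attack the mixed anhydride at its unhindered angeloyl carbonyl, and leaving out nucleophilic catalysts such as DMAP avoids the addition–elimination path that turns Z angelate into E tiglate.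

**Compound list**
1 | 3-methylbut-2-enal | CC(C)=CC=O | starting material
2 | allenylboronic acid pinacol ester (4,4,5,5-tetramethyl-2-(propa-1,2-dien-1-yl)-1,3,2-dioxaborolane) | C=C=CB1OC(C)(C)C(C)(C)O1 | starting material
3 | (S)-6-methylhept-5-en-1-yn-4-ol | C#CC[C@H](O)C=C(C)C | intermediate
4 | dimethyl[(1E,4S)-4-(dimethylalumanyloxy)-2,6-dimethylhepta-1,5-dien-1-yl]alumane | C[Al](C)/C=C(\C)C[C@H](O[Al](C)C)C=C(C)C | intermediate (not isolated)
5 | (S,E)-1-iodo-2,6-dimethylhepta-1,5-dien-4-ol | I/C=C(\C)C[C@H](O)C=C(C)C | intermediate
6 | tert-butyl{[(1E,4S)-1-iodo-2,6-dimethylhepta-1,5-dien-4-yl]oxy}dimethylsilane | I/C=C(\C)C[C@H](O[Si](C)(C)C(C)(C)C)C=C(C)C | intermediate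
7 | 2-[(1E,4S)-4-(tert-butyldimethylsilyloxy)-2,6-dimethylhepta-1,5-dien-1-yl]-4,4,5,5-tetramethyl-1,3,2-dioxaborolane | CC(C)=C[C@@H](O[Si](C)(C)C(C)(C)C)C/C(C)=C/B1OC(C)(C)C(C)(C)O1 | intermediate
8 | (E)-pent-3-en-2-one | C/C=C/C(C)=O | starting material
9 | (4R,5E,8S)-8-(tert-butyldimethylsilyloxy)-4,6,10-trimethylundeca-5,9-dien-2-one | CC(=O)C[C@@H](C)/C=C(\C)C[C@H](O[Si](C)(C)C(C)(C)C)C=C(C)C | intermediate
10 | triethyl phosphonoacetate | CCOC(=O)CP(=O)(OCC)OCC | starting material
11 | ethyl (2E,5R,6E,9S)-9-(tert-butyldimethylsilyloxy)-3,5,7,11-tetramethyldodeca-2,6,10-trienoate | CCOC(=O)/C=C(\C)C[C@@H](C)/C=C(\C)C[C@H](O[Si](C)(C)C(C)(C)C)C=C(C)C | intermediate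
12 | (2E,5R,6E,9S)-9-(tert-butyldimethylsilyloxy)-3,5,7,11-tetramethyldodeca-2,6,10-trienoic acid | OC(=O)/C=C(\C)C[C@@H](C)/C=C(\C)C[C@H](O[Si](C)(C)C(C)(C)C)C=C(C)C | intermediate
13 | (2E,5R,6E,9S)-9-(tert-butyldimethylsilyloxy)-3,5,7,11-tetramethyldodeca-2,6,10-trienoyl chloride | ClC(=O)/C=C(\C)C[C@@H](C)/C=C(\C)C[C@H](O[Si](C)(C)C(C)(C)C)C=C(C)C | intermediate
14 | vinylketene, (5R,6E,9S)-9-(tert-butyldimethylsilyloxy)-5,7,11-trimethyl-3-methylidenedodeca-1,6,10-trien-1-one | O=C=CC(=C)C[C@@H](C)/C=C(\C)C[C@H](O[Si](C)(C)C(C)(C)C)C=C(C)C | intermediate (not isolated)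
15 | 2-methylidenebicyclo[3.1.1]heptan-6-one (longipinane C1–C5, C10, C11; C5 ketone); C3 methyl syn to the C5 bridge, C10 methyl syn to the C1–C3 bridge, (S)-2-(tert-butyldimethylsilyloxy)-4-methylpent-3-enyl chain (C9–C6) anti on C10 | O=C1[C@H]2C(=C)C[C@@H](C)[C@@H]1[C@@]2(C)C[C@H](O[Si](C)(C)C(C)(C)C)C=C(C)C | intermediate
16 | as 15 with free (S)-C8 hydroxyl | O=C1[C@H]2C(=C)C[C@@H](C)[C@@H]1[C@@]2(C)C[C@H](O)C=C(C)C | intermediate
17 | threo epoxy alcohol: as 16 with the C6=C7 alkene as a 3,3-dimethyloxirane (C7 configured as in the target) | O=C1[C@H]2C(=C)C[C@@H](C)[C@@H]1[C@@]2(C)C[C@H](O)[C@H]3OC3(C)C | intermediate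
18 | 8-O-triethylsilyl ether of 17 | O=C1[C@H]2C(=C)C[C@@H](C)[C@@H]1[C@@]2(C)C[C@H](O[Si](CC)(CC)CC)[C@H]3OC3(C)C | intermediate
19 | 1-methylidenelongipinane-5,7,8-triol 8-TES ether (5-OH syn to the C1–C3 bridge, 7,8-trans) | CC[Si](CC)(CC)O[C@H]1C[C@]2(C)[C@@H]3[C@@](O)([C@H]2C(=C)C[C@H]3C)C(C)(C)[C@@H]1O | intermediate
20 | 1-methylidenelongipinane-5,7,8-triol 7,8-bis-TES ether | CC[Si](CC)(CC)O[C@H]1C[C@]2(C)[C@@H]3[C@@](O)([C@H]2C(=C)C[C@H]3C)C(C)(C)[C@@H]1O[Si](CC)(CC)CC | intermediate
21 | C5 methyl oxalate of 20 | CC[Si](CC)(CC)O[C@H]1C[C@]2(C)[C@@H]3[C@@](OC(=O)C(=O)OC)([C@H]2C(=C)C[C@H]3C)C(C)(C)[C@@H]1O[Si](CC)(CC)CC | intermediate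
22 | 7,8-bis(triethylsilyloxy)-1-methylidenelongipinane (C5–H syn to the C1–C3 bridge) | CC[Si](CC)(CC)O[C@H]1C[C@]2(C)[C@@H]3[C@@H]([C@H]2C(=C)C[C@H]3C)C(C)(C)[C@@H]1O[Si](CC)(CC)CC | intermediate
23 | ozonide of 22 (1,2,4-trioxolane spiro at C1) | CC[Si](CC)(CC)O[C@H]1C[C@]2(C)[C@@H]3[C@@H]([C@H]2C4(OCOO4)C[C@H]3C)C(C)(C)[C@@H]1O[Si](CC)(CC)CC | intermediate (not isolated)
24 | 7,8-bis(triethylsilyloxy)longipinan-1-one | CC[Si](CC)(CC)O[C@H]1C[C@]2(C)[C@@H]3[C@@H]([C@H]2C(=O)C[C@H]3C)C(C)(C)[C@@H]1O[Si](CC)(CC)CC | intermediate
25 | 7,8-dihydroxylongipinan-1-one | O[C@H]1C[C@]2(C)[C@@H]3[C@@H]([C@H]2C(=O)C[C@H]3C)C(C)(C)[C@@H]1O | intermediate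
26 | angelic acid, (Z)-2-methylbut-2-enoic acid | C/C=C(/C)C(=O)O | starting material
27 | angelic 2,4,6-trichlorobenzoic mixed anhydride | C/C=C(/C)C(=O)OC(=O)c1c(Cl)cc(Cl)cc1Cl | intermediate (not isolated)
28 | 7,8-bis(angeloyloxy)longipinan-1-one, CNP0109825.1 | C/C=C(/C)C(=O)O[C@H]1C[C@]2(C)[C@@H]3[C@@H]([C@H]2C(=O)C[C@H]3C)C(C)(C)[C@@H]1OC(=O)/C(C)=C\C | target

**Step count and risks**
Total: 19 steps. Longest linear sequence: 19 steps, from 3-methylbut-2-enal (1) to 28.

1. Step 13 (proposed new method). The cyclobutoxyl radical may fragment by C5–C11 cleavage before it is reduced, or the tertiary C6 radical may be quenched (reduction or loss of a hydrogen to an isopropenyl carbinol) before the slow 7-exo closure. The fallback sets out from 18 and removes the oxygen-centred radical altogether. The epoxide is opened at the tertiary carbon with MgBr2·OEt2 (Et2O, −20 °C) to the bromohydrin F1, with the C7–O bond untouched. C7–OH is silylated (TESOTf, 2,6-lutidine) to the bis-TES bromo ketone F2. The cyclobutanone is condensed with 1-amino-2-phenylaziridine to the N-aziridinylimine F3. Slow addition of Bu3SnH/AIBN (benzene, 80 °C) then generates the C6 radical, which adds to the imine carbon C5; the aminyl radical expels styrene and dinitrogen, and the C5 radical takes hydrogen from the stannane on its only open face (tin-mediated radical cyclisation onto an N-aziridinylimine, a known reaction type). The fallback comes back at 22, so steps 14 to 16 are not needed.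

2. Step 9. Deprotonation may occur at C2 instead of the methyl group, the ketene may oligomerise, or facial selectivity may erode at 110 °C. The fallback sets out from 9 and makes the same vinylketene without base. Kinetic enolisation at the methyl group (LiN(iPr)2, THF, −78 °C; PhNTf2) should give the enol triflate F4. Sonogashira coupling with tert-butoxyethyne (Pd(PPh3)4, CuI, Et3N) gives the enynyl tert-butyl ether F5. Warming F5 in dilute toluene (80–90 °C) expels 2-methylpropene by a retro-ene reaction and releases vinylketene 14, with the exocyclic methylene already in place; it cyclises to 15 (thermal ketene generation from tert-butyl ynol ethers with intramolecular [2+2] capture is known). The fallback comes back at 15 and bypasses steps 6 to 8.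

3. Step 19. Acylation of the neopentylic C7–OH may stall, and prolonged heating may isomerise angelate to tiglate. The fallback sets out from 25 and builds the Z alkenes on the molecule. Esterification of both hydroxyls with 2-[bis(2,2,2-trifluoroethoxy)phosphoryl]propanoic acid (DCC, CH2Cl2; acylation through the phosphonoketene tolerates hindered alcohols) gives the bis-phosphonopropionate F6. A double Still–Gennari olefination with acetaldehyde (KN(SiMe3)2, 18-crown-6, THF, −78 °C) should then give both Z-2-methylbut-2-enoates. The fallback comes back at 28.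

**Further compounds**
F1 | step 13 | bromohydrin: as 18 with the epoxide opened to C6–Br and C7–OH | O=C1[C@H]2C(=C)C[C@@H](C)[C@@H]1[C@@]2(C)C[C@H](O[Si](CC)(CC)CC)[C@@H](O)C(C)(C)Br
F2 | step 13 | 7,8-bis-TES bromo ketone | O=C1[C@H]2C(=C)C[C@@H](C)[C@@H]1[C@@]2(C)C[C@H](O[Si](CC)(CC)CC)[C@@H](O[Si](CC)(CC)CC)C(C)(C)Br
F3 | step 13 | N-(2-phenylaziridin-1-yl)imine of F2 at C5 | c1ccccc1C1CN1N=C2[C@H]3C(=C)C[C@@H](C)[C@@H]2[C@@]3(C)C[C@H](O[Si](CC)(CC)CC)[C@@H](O[Si](CC)(CC)CC)C(C)(C)Br
F4 | step 9 | enol triflate of 9 at the methyl side, (4R,5E,8S)-8-(tert-butyldimethylsilyloxy)-4,6,10-trimethylundeca-1,5,9-trien-2-yl triflate | C=C(OS(=O)(=O)C(F)(F)F)C[C@@H](C)/C=C(\C)C[C@H](O[Si](C)(C)C(C)(C)C)C=C(C)C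
F5 | step 9 | enynyl tert-butyl ether, 1-tert-butoxy-3-methylidene-alk-1-yne from F4 | CC(C)(C)OC#CC(=C)C[C@@H](C)/C=C(\C)C[C@H](O[Si](C)(C)C(C)(C)C)C=C(C)C
F6 | step 19 | 7,8-bis{2-[bis(2,2,2-trifluoroethoxy)phosphoryl]propanoate} of 25 | CC(C(=O)O[C@H]1C[C@]2(C)[C@@H]3[C@@H]([C@H]2C(=O)C[C@H]3C)C(C)(C)[C@@H]1OC(=O)C(C)P(=O)(OCC(F)(F)F)OCC(F)(F)F)P(=O)(OCC(F)(F)F)OCC(F)(F)F
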